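**Strategy.** The cyclobutane is read as a masked prenyl group: its CH(CH2–core) and CMe2 atoms, with the exocyclic CH2 on the quaternary dienone carbon, are CH2–CH=CMe2, and its CH2 and CH(isopropenyl) atoms are the vinyl end of isoprene. The precursor is therefore the gem-diprenyl chromanone acid, whose own side-chain CO2H is esterified with 2-methylidenebut-3-en-1-ol. A triplet-sensitised [2+2] photocycloaddition of this tethered diene to one of the two diastereotopic prenyl groups closes the cyclobutane last and sets the quaternary centre and both ring CH centres in one event, relayed from the benzylic centre through a temporary macrolactone. Pd/formate hydrogenolysis then turns the tether CH2O into the isopropenyl methyl and frees the acid.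

Key step: step 9

Remark on the chemistry: the enolised tricarbonyl unit of 12 and 15–17 is written in the tautomer of the target SMILES (5-OH chelated to C4=O, C7=O); ring positions follow chromanone numbering (O1, C2, C3, C4, C4a, C5, C6, C7, C8, C8a).

Step 1
Reactants: 1 phloroglucinol; 2 tigloyl chloride [(E)-2-methylbut-2-enoyl chloride]
Product: 3 (E)-2-methyl-1-(2,4,6-trihydroxyphenyl)but-2-en-1-one
Conditions: AlCl3 (3 equiv), PhNO2/CH2Cl2, 0 °C → rt; aq. HCl
Reagents that add atoms: none
Why: Friedel–Crafts acylation of the threefold-symmetric, highly activated arene should stop after one acyl group because the ketone deactivates the ring, and working cold should preserve the open enone needed for the catalytic ring closure (no stereocentre formed).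

Step 2
Reactants: 3 (E)-2-methyl-1-(2,4,6-trihydroxyphenyl)but-2-en-1-one
Product: 5 (2R,3R)-5,7-dihydroxy-2,3-dimethylchroman-4-one, via cis-(2R,3S)-chromanone 4 (not isolated)
Conditions: quinine (10 mol%), PhCl, rt; after full conversion DBU (0.2 equiv), rt
Reagents that add atoms: none
Why: Cinchona-alkaloid-catalysed intramolecular oxa-Michael addition, in which quinine as a chiral general base delivers one of the two equivalent ortho-hydroxyls to one face of the tigloyl β-carbon and is expected to set C2 as R (kinetic protonation gives cis 4), followed by base-mediated enolisation that epimerises C3 to the more stable trans (2R,3R) isomer with both methyl groups equatorial.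

Step 3
Reactants: 5 (2R,3R)-5,7-dihydroxy-2,3-dimethylchroman-4-one; 6 prenyl bromide (1-bromo-3-methylbut-2-ene)
Product: 7 (2R,3R)-5,7-dihydroxy-2,3-dimethyl-6-(3-methylbut-2-enyl)chroman-4-one
Conditions: 6 (1.05 equiv), 10% aq. KOH, 0 °C
Reagents that add atoms: none
Why: Phenoxide C-alkylation (C-prenylation): C6 lies between the two hydroxyl-bearing carbons and para to the ring ether oxygen and should be the main site of attack (C8 and O-alkylated isomers are removed by chromatography), and the group placed here also blocks C6 for the next step; no stereocentre is formed and C3 stays trans under base.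

Step 4
Reactants: 7 (2R,3R)-5,7-dihydroxy-2,3-dimethyl-6-(3-methylbut-2-enyl)chroman-4-one; 8 (E)-cinnamaldehyde
Product: 9 lactol: chromanone 7 with O7 and C8 bridged by –CH(OH)–CH2–CH(Ph)– (CHPh carbon S and bonded to C8; anomeric mixture)
Conditions: (S)-α,α-diphenylprolinol trimethylsilyl ether (20 mol%), PhCO2H (20 mol%), CH2Cl2, 0 °C → rt
Reagents that add atoms: none
Why: Iminium-catalysed Friedel–Crafts-type Michael addition followed by hemiacetalisation: C8 is the only free ring carbon, and the (S)-diarylprolinol silyl ether shields one face of the E-iminium ion so that the arene adds to the Si face of the β-carbon and sets the benzylic centre as S by catalyst control, independent of the remote chromanone centres.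

Step 5
Reactants: 9 lactol
Product: 10 lactone: as 9 with C=O in place of CHOH (a 4-phenyl-3,4-dihydrocoumarin ring fused at O7/C8; 4S, chromanone 2R,3R)
Conditions: Ag2CO3 on Celite, toluene, 80 °C
Reagents that add atoms: none
Why: Fétizon oxidation converts lactols to lactones under neutral conditions and should leave the chelated phenol, the prenyl group and all three stereocentres untouched.

Step 6
Reactants: 10 lactone; 6 prenyl bromide
Product: 12 (3S)-3-[(2R,3R)-5-hydroxy-2,3-dimethyl-6,6-bis(3-methylbut-2-enyl)-4,7-dioxo-3,4,6,7-tetrahydro-2H-chromen-8-yl]-3-phenylpropanoic acid, via ring-opened monoprenyl acid 11 (not isolated)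
Conditions: 6 (1.5 equiv), 10% aq. KOH, 0 °C; then 1 M HCl
Reagents that add atoms: potassium hydroxide, [K+].[OH-]
Why: Saponification of the aryl lactone followed by dearomative C-alkylation of the polyphenoxide (the classical route from 3-alkyl acylphloroglucinols to gem-dialkyl β-triketones): C6, flanked by two oxyanions, should be more nucleophilic than the fully substituted C8, and since both groups on C6 are identical no stereocentre is created.

Step 7
Reactants: 13 2-methyl-2-vinyloxirane (isoprene monoxide, racemic)
Product: 14 2-methylidenebut-3-en-1-ol
Conditions: LDA, Et2O, 0 °C → rt; H2O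
Reagents that add atoms: none
Why: Base-induced isomerisation of an epoxide to an allylic alcohol: the amide base removes a methyl proton with opening of the adjacent C–O bond, giving the 2-hydroxymethyl-1,3-diene (no stereocentre).

Step 8
Reactants: 12 gem-diprenyl acid; 14 2-methylidenebut-3-en-1-ol
Product: 15 2-methylidenebut-3-enyl ester of 12
Conditions: EDC·HCl, DMAP (cat.), CH2Cl2, 0 °C → rt
Reagents that add atoms: none
Why: Carbodiimide (Steglich-type) esterification of the side-chain acid; any enol ester formed at the acidic ring hydroxyl is itself an acyl donor that DMAP should pass on to the alcohol, and no stereocentre is touched.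

Step 9
Reactants: 15 2-methylidenebut-3-enyl ester of 12
Product: 16 bridged macrolactone: (6R)-dienone carrying one prenyl group and a CH2 link to a cis-1,3-disubstituted 2,2-dimethylcyclobutane, whose other ring CH bears C(=CH2)CH2O–C(=O)CH2– closing a 13-membered lactone to the (S)-CHPh carbon on C8
Conditions: [Ir(dF(CF3)ppy)2(dtbbpy)]PF6 (2 mol%), blue LEDs (450 nm), degassed CH2Cl2 (1 mM), rt
Reagents that add atoms: none
Why: The photoexcited Ir complex (triplet energy about 61 kcal/mol) should sensitise only the 2-substituted 1,3-diene (about 59 kcal/mol), not the isolated alkenes or the chelated vinylogous-acid core; the diene triplet adds through its unsubstituted vinyl CH2 to the CH carbon of a prenyl C=C, and the resulting tertiary-alkyl/allyl 1,4-biradical recombines at the nearer allyl terminus after spin inversion. The closest known reaction is the visible-light, energy-transfer intramolecular [2+2] photocycloaddition of 1,3-dienes with tethered alkenes. The cyclobutane is thus closed by a stepwise [2+2] (radical addition, then 1,4-biradical recombination), while the first C–C bond at the same time closes the temporary 13-membered lactone. C6 is controlled by the (S)-benzylic centre: the two prenyl groups crowd both faces on the C7 side, so the side-chain C–H should lie in the ring plane towards C7=O with phenyl and the CH2CO2 arm above and below the flat C8a–O1 side, and the arm can bridge only to the prenyl group on its own face (giving 6R); the ring CH bearing the CH2 link is set by the macrocycle, which should turn the CMe2 carbon away from the dienone, and the ring CH bearing the propenyl unit is then cis because a ten-atom 1,3-bridge across a cyclobutane can only be cis. The step needs sensitisation of the diene alone, bonding through the vinyl rather than the 1,1-disubstituted diene terminus, and choice of one of two diastereotopic prenyl groups and of one alkene face; these rest on the triplet energies, on formation of the most stabilised biradical at the least hindered termini, and on the ester tether anchored at the stereocentre, with high dilution suppressing diene dimerisation.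

Step 10
Reactants: 16 bridged macrolactone
Product: 17 (3S)-3-[(2R,3R,6R)-6-{[(1R,3S)-2,2-dimethyl-3-(prop-1-en-2-yl)cyclobutyl]methyl}-5-hydroxy-2,3-dimethyl-6-(3-methylbut-2-enyl)-4,7-dioxo-3,4,6,7-tetrahydro-2H-chromen-8-yl]-3-phenylpropanoic acid
Conditions: Pd2(dba)3 (2.5 mol%), PBu3 (10 mol%), HCO2H, Et3N, THF, 40 °C
Reagents that add atoms: none
Why: Tsuji–Trost-type hydrogenolysis: Pd(0) ionises the allylic ester to a 2-substituted π-allyl complex and the carboxylate, and hydride from formate is delivered to either of the two equivalent CH2 termini, so the tether CH2–O becomes the isopropenyl methyl and the acid is released without touching the stereocentres or the other alkenes.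

**Compound list**

1 | phloroglucinol | Oc1cc(O)cc(O)c1 | starting material
2 | tigloyl chloride | C/C=C(\C)C(=O)Cl | starting material
3 | (E)-2-methyl-1-(2,4,6-trihydroxyphenyl)but-2-en-1-one | C/C=C(\C)C(=O)c1c(O)cc(O)cc1O | intermediate
4 | cis-(2R,3S)-5,7-dihydroxy-2,3-dimethylchroman-4-one | Oc1cc(O)c2c(c1)O[C@H](C)[C@H](C)C2=O | intermediate
5 | (2R,3R)-5,7-dihydroxy-2,3-dimethylchroman-4-one | Oc1cc(O)c2c(c1)O[C@H](C)[C@@H](C)C2=O | intermediate
6 | prenyl bromide | CC(C)=CCBr | starting material
7 | (2R,3R)-5,7-dihydroxy-2,3-dimethyl-6-(3-methylbut-2-enyl)chroman-4-one | Oc1c(CC=C(C)C)c(O)c2c(c1)O[C@H](C)[C@@H](C)C2=O | intermediate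
8 | (E)-cinnamaldehyde | O=C/C=C/c1ccccc1 | starting material
9 | lactol (O7/C8-fused 2-hydroxy-4-phenylchroman ring, 4S, anomeric mixture) | OC1C[C@@H](c2ccccc2)c2c(O1)c(CC=C(C)C)c(O)c1c2O[C@H](C)[C@@H](C)C1=O | intermediate
10 | lactone (O7/C8-fused 4-phenyl-3,4-dihydrocoumarin ring, 4S) | O=C1C[C@@H](c2ccccc2)c2c(O1)c(CC=C(C)C)c(O)c1c2O[C@H](C)[C@@H](C)C1=O | intermediate
11 | (3S)-3-[(2R,3R)-5,7-dihydroxy-2,3-dimethyl-6-(3-methylbut-2-enyl)-4-oxochroman-8-yl]-3-phenylpropanoic acid | OC(=O)C[C@@H](c1ccccc1)c1c(O)c(CC=C(C)C)c(O)c2c1O[C@H](C)[C@@H](C)C2=O | intermediate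
12 | (3S)-3-[(2R,3R)-5-hydroxy-2,3-dimethyl-6,6-bis(3-methylbut-2-enyl)-4,7-dioxo-3,4,6,7-tetrahydro-2H-chromen-8-yl]-3-phenylpropanoic acid | CC(C)=CCC1(CC=C(C)C)C(=O)C([C@@H](CC(=O)O)c2ccccc2)=C2O[C@H](C)[C@@H](C)C(=O)C2=C1O | intermediate
13 | 2-methyl-2-vinyloxirane (racemic) | CC1(C=C)CO1 | starting material
14 | 2-methylidenebut-3-en-1-ol | C=CC(=C)CO | intermediate
15 | 2-methylidenebut-3-enyl ester of 12 | C=CC(=C)COC(=O)C[C@@H](c1ccccc1)C1=C2O[C@H](C)[C@@H](C)C(=O)C2=C(O)C(CC=C(C)C)(CC=C(C)C)C1=O | intermediate
16 | bridged macrolactone (cyclobutane and C6 configured as in 17) | C=C(CO4)[C@@H]1C[C@H](C[C@@]2(CC=C(C)C)C(=O)C([C@@H](CC4=O)c3ccccc3)=C3O[C@H](C)[C@@H](C)C(=O)C3=C2O)C1(C)C | intermediate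
17 | CNP0103716.3 | C=C(C)[C@@H]1C[C@H](C[C@@]2(CC=C(C)C)C(=O)C([C@@H](CC(=O)O)c3ccccc3)=C3O[C@H](C)[C@@H](C)C(=O)C3=C2O)C1(C)C | target

**Totals.** Total step count: 10. Longest linear sequence: 9 steps (steps 1–6 and 8–10; step 7 is a one-step side branch).

**Steps most likely to fail**

1. Step 9. The diene triplet may dimerise or close through its 1,1-disubstituted double bond instead of macrocyclising through the vinyl group. The arm may bridge to the other prenyl group or the other alkene face, because the rotamer argument is a conformational expectation only. The enolised core may also quench the sensitiser. The fallback separates ring closure from the setting of C6 and sets out from lactone 10. Base-catalysed ring-opening transesterification of 10 with dienol 14 (DMAP, Et3N, CH2Cl2) should give the aromatic dienyl ester F1, in which only one prenyl group is present and the chromophore is a photostable chelated hydroxyaryl ketone. The same sensitised [2+2] photocycloaddition on F1 then closes the cyclobutane as the aromatic ansa-macrolactone F2. Dearomative C-prenylation of F2 with 6 (NaH, toluene, 0 °C) must take place on the face of C6 opposite the bridge and returns to the route at 16.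

2. Step 4. Addition of the fully flanked, acyl-deactivated C8 to the iminium ion may be too slow, so that oxa-Michael addition or loss of facial control takes over. The fallback sets out from 7. Heating 7 with commercial 5-benzylidene-2,2-dimethyl-1,3-dioxane-4,6-dione and Et3N in MeCN (Michael addition of C8, then lactonisation with loss of acetone and CO2) should give lactone 10 together with its benzylic epimer, the (4R)-lactone F3. The two are diastereomers, are separated by chromatography, and 10 re-enters the route at step 6.

3. Step 3. Alkylation may go to C8 or to the 7-oxygen instead of C6. The fallback sets out from 3, where the two free ring carbons are equivalent. C-prenylation of 3 with 6 (aq. KOH, 0 °C, short contact time) should give the prenylated acylphloroglucinol F4. Quinine-catalysed oxa-Michael addition through the less hindered ortho-hydroxyl (the one not flanked by the prenyl group) should give the cis-6-prenylchromanone F5, and DBU epimerisation at C3 returns to the route at 7.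

Further compounds
F1 | step 9 | 2-methylidenebut-3-enyl (3S)-3-[(2R,3R)-5,7-dihydroxy-2,3-dimethyl-6-(3-methylbut-2-enyl)-4-oxochroman-8-yl]-3-phenylpropanoate | C=CC(=C)COC(=O)C[C@@H](c1ccccc1)c1c(O)c(CC=C(C)C)c(O)c2c1O[C@H](C)[C@@H](C)C2=O
F2 | step 9 | aromatic ansa-macrolactone (5,7-dihydroxychromanone with the C6–CH2–cyclobutane and C8–CH(Ph)CH2CO2 arms joined through the ester; cyclobutane as in 16) | C=C(CO4)[C@@H]1C[C@H](Cc2c(O)c([C@@H](CC4=O)c3ccccc3)c3O[C@H](C)[C@@H](C)C(=O)c3c2O)C1(C)C
F3 | step 4 | (4R)-lactone, benzylic epimer of 10 | O=C1C[C@H](c2ccccc2)c2c(O1)c(CC=C(C)C)c(O)c1c2O[C@H](C)[C@@H](C)C1=O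
F4 | step 3 | (E)-2-methyl-1-[2,4,6-trihydroxy-3-(3-methylbut-2-enyl)phenyl]but-2-en-1-one | C/C=C(\C)C(=O)c1c(O)cc(O)c(CC=C(C)C)c1O
F5 | step 3 | cis-(2R,3S)-5,7-dihydroxy-2,3-dimethyl-6-(3-methylbut-2-enyl)chroman-4-one | Oc1c(CC=C(C)C)c(O)c2c(c1)O[C@H](C)[C@H](C)C2=O
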